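The route rests on opening ring C of the isocoumarin at C4a–C4 and O2–C3. The C1 carboxyl sits on C8a of ring B. Its neighbour C8 carries the diaryl ether oxygen, so C4a–H is the only ortho C–H that a carboxylate-bound metal can reach. One rhodium-catalysed operation joins this carbon to a hexanoyl sulfoxonium ylide, which brings C4, C3 and the pentyl chain, and then lactonises. The precursor is a 2-aryloxy-4-methoxybenzoic acid whose ring A already bears the 2-oxoheptyl chain, with its own acid masked as benzyl ester and both phenols as benzyl ethers. Only ring B can direct, and neutral hydrogenolysis ends the synthesis.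

Key step: step 10

Remark on the chemistry: the target has no stereocentre, so 9 and 14, each with one transient sp3 centre, are racemic. Rings B and C carry isocoumarin numbers. Ring A is numbered as the target acid (C1 carboxyl, C2 and C4 oxygen, C3–H, C5 ether oxygen, C6 side chain).

Step 1
Reactants: 1 5-bromo-2,4-dihydroxybenzoic acid
Product: 2 benzyl 2,4-bis(benzyloxy)-5-bromobenzoate
Conditions: BnBr (3.5 equiv), K2CO3, DMF, 60 °C
Reagents that add atoms: benzyl bromide, BrCc1ccccc1
Why: Williamson etherification and carboxylate alkylation (SN2) put one hydrogenolysable group on all three acidic oxygens, so ring A can later be unmasked without the acid that would lactonise or decarboxylate a free 2-(2-oxoheptyl)resorcylic acid.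

Step 2
Reactants: 2 benzyl 2,4-bis(benzyloxy)-5-bromobenzoate
Product: 4 benzyl 2,4-bis(benzyloxy)-5-hydroxybenzoate, via aryl pinacol boronate 3 (not isolated)
Conditions: B2pin2, PdCl2(dppf) (3 mol %), KOAc, 1,4-dioxane, 90 °C; filtration, then NaBO3·4H2O, THF/H2O, rt
Reagents that add atoms: bis(pinacolato)diboron, CC1(C)OB(OC1(C)C)B1OC(C)(C)C(C)(C)O1 (boryl group of 3); sodium perborate, [Na+].[O-]OB=O (oxygen of 4)
Why: Miyaura borylation followed by ipso-oxidation of the C–B bond (1,2-aryl shift to peroxide oxygen) turns C5–Br into C5–OH under conditions too mild to touch the benzyl ester.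

Step 3
Reactants: 5 3-chloro-2-(chloromethyl)prop-1-ene; 6 butylmagnesium chloride
Product: 7 2-(chloromethyl)hept-1-ene
Conditions: 5 (3 equiv), Li2CuCl4 (3 mol %), THF, −30 to 0 °C; distillation
Reagents that add atoms: none
Why: In this copper-catalysed allylic substitution with a Grignard reagent, SN2 and SN2' attack give the same product because 5 is symmetric, and the excess of 5 keeps the second chloride in place.

Step 4
Reactants: 4 benzyl 2,4-bis(benzyloxy)-5-hydroxybenzoate; 7 2-(chloromethyl)hept-1-ene
Product: 8 benzyl 2,4-bis(benzyloxy)-5-[(2-methylideneheptyl)oxy]benzoate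
Conditions: K2CO3, DMF, 60 °C
Reagents that add atoms: none
Why: This is a Williamson ether synthesis between a lightly hindered phenoxide and a primary allylic chloride.

Step 5
Reactants: 8 benzyl 2,4-bis(benzyloxy)-5-[(2-methylideneheptyl)oxy]benzoate
Product: 10 benzyl 4,6-bis(benzyloxy)-3-hydroxy-2-(2-methylideneheptyl)benzoate, via cyclohexadienone 9 (not isolated)
Conditions: N,N-diethylaniline, 195 °C, Ar
Reagents that add atoms: none
Why: In this aromatic Claisen rearrangement the [3,3] shift can end productively only at C6, because the other ortho carbon C4 bears a benzyloxy group, so one step places the seven-carbon chain (ketone masked as a 1,1-disubstituted alkene) and frees the C5 phenol, while the basic solvent suppresses acid-induced closure to a dihydrobenzofuran.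

Step 6
Reactants: 10 benzyl 4,6-bis(benzyloxy)-3-hydroxy-2-(2-methylideneheptyl)benzoate; 11 2-fluoro-4-methoxybenzaldehyde
Product: 12 benzyl 4,6-bis(benzyloxy)-3-(2-formyl-5-methoxyphenoxy)-2-(2-methylideneheptyl)benzoate
Conditions: K2CO3, dry DMF, 110 °C
Reagents that add atoms: none
Why: In this nucleophilic aromatic substitution (addition–elimination) the ortho formyl group, a stronger acceptor than an ester, stabilises the Meisenheimer adduct, and the alkene mask avoids a free ketone that would close onto the phenol (benzofuran) or, through its acidic CH2, onto the aldehyde (aldol).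

Step 7
Reactants: 12 benzyl 4,6-bis(benzyloxy)-3-(2-formyl-5-methoxyphenoxy)-2-(2-methylideneheptyl)benzoate
Product: 13 2-[4,6-bis(benzyloxy)-3-[(benzyloxy)carbonyl]-2-(2-methylideneheptyl)phenoxy]-4-methoxybenzoic acid
Conditions: NaClO2, NaH2PO4, 2-methyl-2-butene (large excess), t-BuOH/THF/H2O, 0 °C to rt
Reagents that add atoms: sodium chlorite, [Na+].[O-]Cl=O
Why: The Pinnick oxidation converts only the aldehyde, gives the free ring B acid directly with no ester to hydrolyse, and uses the excess trisubstituted alkene to intercept hypochlorous acid before it reaches the side-chain alkene or the electron-rich rings.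

Step 8
Reactants: 13 2-[4,6-bis(benzyloxy)-3-[(benzyloxy)carbonyl]-2-(2-methylideneheptyl)phenoxy]-4-methoxybenzoic acid
Product: 15 2-[4,6-bis(benzyloxy)-3-[(benzyloxy)carbonyl]-2-(2-oxoheptyl)phenoxy]-4-methoxybenzoic acid, via vicinal diol 14 (not isolated)
Conditions: OsO4 (2 mol %), NaIO4 (4 equiv), 2,6-lutidine, 1,4-dioxane/H2O, rt
Reagents that add atoms: osmium tetroxide, O=[Os](=O)(=O)=O; sodium periodate, [Na+].[O-]I(=O)(=O)=O
Why: In the Lemieux–Johnson oxidation OsO4 dihydroxylates the only C=C bond and periodate cleaves diol 14 to the ketone, and running it after the aldehyde is gone means the newly acidic C6–CH2 never meets a formyl group, while fully etherified arenes are inert to periodate.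

Step 9
Reactants: 16 trimethylsulfoxonium iodide; 17 hexanoyl chloride
Product: 19 dimethylsulfoxonium 2-oxoheptylide, via dimethylsulfoxonium methylide 18 (not isolated)
Conditions: 16 (3 equiv), KOt-Bu (3 equiv), THF, reflux; then 17, 0 °C to rt
Reagents that add atoms: none
Why: The Corey–Chaykovsky methylide is C-acylated by the acid chloride, and a second equivalent of 18 removes the acidic proton to give the carbonyl-stabilised ylide.

Step 10
Reactants: 15 2-[4,6-bis(benzyloxy)-3-[(benzyloxy)carbonyl]-2-(2-oxoheptyl)phenoxy]-4-methoxybenzoic acid; 19 dimethylsulfoxonium 2-oxoheptylide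
Product: 21 benzyl 4,6-bis(benzyloxy)-3-[(6-methoxy-1-oxo-3-pentyl-1H-isochromen-8-yl)oxy]-2-(2-oxoheptyl)benzoate, via ring B keto acid 20 (not isolated)
Conditions: [Cp*RhCl2]2 (5 mol %), AgSbF6 (20 mol %), NaOAc (0.5 equiv), 19 (1.5 equiv), 1,2-dichloroethane, 90 °C, Ar
Reagents that add atoms: none
Why: The ring B carboxylate binds the cationic Cp*Rh fragment of trivalent rhodium, and acetate-assisted metalation–deprotonation at C4a gives a five-membered rhodacycle; the ylide carbon then coordinates, dimethyl sulfoxide leaves, the resulting carbene inserts into the Rh–C bond (C4a–C4), and protodemetalation releases keto acid 20. Ring C closes by 6-exo-trig addition of the carboxyl O–H to the new ketone, followed by loss of water from the lactol, which forms O2–C3 and the six-membered enol lactone. The closest known reaction type is the [Cp*RhCl2]2- or [Ru(p-cymene)Cl2]2-catalysed annulation of benzoic acids with alpha-carbonyl sulfoxonium ylides to 3-substituted isocoumarins. No stereocentre is created. The required site selectivity is built in, because C8 is blocked by the ether oxygen, ring A has no C–H next to either the ether or its carboxyl carbon, and the ring A carboxyl, being an ester, cannot bind as a carboxylate. The two similar keto-carboxyl pairs stay distinct because the ring A benzyl ester has no O–H for lactol formation and is shielded by two ortho substituents, and benzyl groups tolerate the Lewis-acidic medium and the water that is formed.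

Step 11
Reactants: 21 benzyl 4,6-bis(benzyloxy)-3-[(6-methoxy-1-oxo-3-pentyl-1H-isochromen-8-yl)oxy]-2-(2-oxoheptyl)benzoate
Product: 22 beta-collatolic acid
Conditions: H2 (1 atm), 10% Pd/C, EtOAc, rt, stopped once the benzyl groups are gone
Reagents that add atoms: none
Why: Catalytic hydrogenolysis cleaves the three benzylic C–O bonds under neutral conditions at room temperature, so the freed ring A keto acid meets neither the acid that would lactonise or decarboxylate it nor the base that would open ring C, and the conjugated trisubstituted C3=C4 bond and the ketone should be reduced far more slowly than benzyl groups are lost.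

Compound list
1 | 5-bromo-2,4-dihydroxybenzoic acid | OC(=O)c1cc(Br)c(O)cc1O | starting material
2 | benzyl 2,4-bis(benzyloxy)-5-bromobenzoate | O=C(OCc1ccccc1)c1cc(Br)c(OCc2ccccc2)cc1OCc1ccccc1 | intermediate
3 | benzyl 2,4-bis(benzyloxy)-5-(4,4,5,5-tetramethyl-1,3,2-dioxaborolan-2-yl)benzoate (not isolated) | O=C(OCc1ccccc1)c1cc(B2OC(C)(C)C(C)(C)O2)c(OCc2ccccc2)cc1OCc1ccccc1 | intermediate
4 | benzyl 2,4-bis(benzyloxy)-5-hydroxybenzoate | O=C(OCc1ccccc1)c1cc(O)c(OCc2ccccc2)cc1OCc1ccccc1 | intermediate
5 | 3-chloro-2-(chloromethyl)prop-1-ene | C=C(CCl)CCl | starting material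
6 | butylmagnesium chloride | CCCC[Mg]Cl | starting material
7 | 2-(chloromethyl)hept-1-ene | C=C(CCl)CCCCC | intermediate
8 | benzyl 2,4-bis(benzyloxy)-5-[(2-methylideneheptyl)oxy]benzoate | C=C(CCCCC)COc1cc(C(=O)OCc2ccccc2)c(OCc2ccccc2)cc1OCc1ccccc1 | intermediate
9 | benzyl 2,4-bis(benzyloxy)-6-(2-methylideneheptyl)-5-oxocyclohexa-1,3-diene-1-carboxylate (racemic, not isolated) | C=C(CCCCC)CC1C(=O)C(OCc2ccccc2)=CC(OCc2ccccc2)=C1C(=O)OCc1ccccc1 | intermediate
10 | benzyl 4,6-bis(benzyloxy)-3-hydroxy-2-(2-methylideneheptyl)benzoate | C=C(CCCCC)Cc1c(O)c(OCc2ccccc2)cc(OCc2ccccc2)c1C(=O)OCc1ccccc1 | intermediate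
11 | 2-fluoro-4-methoxybenzaldehyde | O=Cc1ccc(OC)cc1F | starting material
12 | benzyl 4,6-bis(benzyloxy)-3-(2-formyl-5-methoxyphenoxy)-2-(2-methylideneheptyl)benzoate | O=Cc1ccc(OC)cc1Oc1c(CC(=C)CCCCC)c(C(=O)OCc2ccccc2)c(OCc2ccccc2)cc1OCc1ccccc1 | intermediate
13 | 2-[4,6-bis(benzyloxy)-3-[(benzyloxy)carbonyl]-2-(2-methylideneheptyl)phenoxy]-4-methoxybenzoic acid | OC(=O)c1ccc(OC)cc1Oc1c(CC(=C)CCCCC)c(C(=O)OCc2ccccc2)c(OCc2ccccc2)cc1OCc1ccccc1 | intermediate
14 | 2-[4,6-bis(benzyloxy)-3-[(benzyloxy)carbonyl]-2-[2-hydroxy-2-(hydroxymethyl)heptyl]phenoxy]-4-methoxybenzoic acid (racemic, not isolated) | OC(=O)c1ccc(OC)cc1Oc1c(CC(O)(CO)CCCCC)c(C(=O)OCc2ccccc2)c(OCc2ccccc2)cc1OCc1ccccc1 | intermediate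
15 | 2-[4,6-bis(benzyloxy)-3-[(benzyloxy)carbonyl]-2-(2-oxoheptyl)phenoxy]-4-methoxybenzoic acid | OC(=O)c1ccc(OC)cc1Oc1c(CC(=O)CCCCC)c(C(=O)OCc2ccccc2)c(OCc2ccccc2)cc1OCc1ccccc1 | intermediate
16 | trimethylsulfoxonium iodide | C[S+](C)(C)=O.[I-] | starting material
17 | hexanoyl chloride | CCCCCC(Cl)=O | starting material
18 | dimethylsulfoxonium methylide (not isolated) | C=S(C)(C)=O | intermediate
19 | dimethylsulfoxonium 2-oxoheptylide | CCCCCC(=O)C=S(C)(C)=O | intermediate
20 | 2-[4,6-bis(benzyloxy)-3-[(benzyloxy)carbonyl]-2-(2-oxoheptyl)phenoxy]-4-methoxy-6-(2-oxoheptyl)benzoic acid (not isolated) | OC(=O)c1c(CC(=O)CCCCC)cc(OC)cc1Oc1c(CC(=O)CCCCC)c(C(=O)OCc2ccccc2)c(OCc2ccccc2)cc1OCc1ccccc1 | intermediate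
21 | benzyl 4,6-bis(benzyloxy)-3-[(6-methoxy-1-oxo-3-pentyl-1H-isochromen-8-yl)oxy]-2-(2-oxoheptyl)benzoate | CCCCCC(=O)Cc1c(Oc2cc(OC)cc3cc(CCCCC)oc(=O)c23)c(OCc2ccccc2)cc(OCc2ccccc2)c1C(=O)OCc1ccccc1 | intermediate
22 | beta-collatolic acid, 2,4-dihydroxy-5-[(6-methoxy-1-oxo-3-pentyl-1H-isochromen-8-yl)oxy]-6-(2-oxoheptyl)benzoic acid | CCCCCC(=O)Cc1c(Oc2cc(OC)cc3cc(CCCCC)oc(=O)c23)c(O)cc(O)c1C(=O)O | target

Total step count: 11. Longest linear sequence: 9 steps (1, 2, 4, 5, 6, 7, 8, 10, 11).

Steps most likely to fail

Step 10.
- **Risk:** Metalation may be slow because the bulky ortho aryloxy group twists the carboxylate. Carbene transfer from an alkyl-substituted ylide may also be sluggish. The acid may be O-alkylated by protonated ylide, and long heating may cause lactonisation on ring A with loss of benzyl alcohol.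
- **Fallback:** Ring C is closed before the ether bond is made. Commercial 2-fluoro-4-methoxybenzoic acid, whose acid is flanked only by a small fluorine, is annulated with 19 under the rhodium conditions. It passes through 2-fluoro-4-methoxy-6-(2-oxoheptyl)benzoic acid F1 to 8-fluoro-6-methoxy-3-pentylisocoumarin F2.
- Phenol 10 then displaces the fluoride, which stands ortho to the carbon bearing the lactone carbonyl (K2CO3, dry DMF, 100 °C). This gives the alkene-bearing diaryl ether F3.
- OsO4/NaIO4/2,6-lutidine should attack the isolated 1,1-disubstituted alkene in preference to the conjugated, acyloxy-substituted C3=C4 bond. Through the diol F4 this delivers 21.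
- The fallback sets out from 10 and 19 and returns at 21.

Step 6.
- **Risk:** Substitution may be slow because the phenoxide is flanked on both sides and the methoxy group para to the formyl group weakens its pull. Long heating invites benzyl transfer from the ester to the phenoxide.
- **Fallback:** A copper-catalysed Ullmann-type coupling replaces addition–elimination. Phenol 10 is coupled with commercial 2-bromo-4-methoxybenzoic acid (CuI, N,N-dimethylglycine, Cs2CO3, 1,4-dioxane, 100 °C). The ortho carboxylate assists oxidative addition at copper.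
- The fallback sets out from 10 and returns directly at acid 13, so step 7 is no longer needed.

Step 11.
- **Risk:** The C3=C4 bond of ring C may be over-reduced, or debenzylation may stall before all three groups are lost.
- **Fallback:** Lewis-acid debenzylation with a cation scavenger replaces hydrogenation (BCl3, pentamethylbenzene, CH2Cl2, −78 °C, cold aqueous quench). This cleaves aryl benzyl ethers and the benzyl ester. It should leave the C6 methyl ether, which has no neighbouring carbonyl for chelation, and all C=C bonds untouched.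
- The fallback sets out from 21 and returns at 22.

Further compounds
F1 | step 10 | 2-fluoro-4-methoxy-6-(2-oxoheptyl)benzoic acid | OC(=O)c1c(F)cc(OC)cc1CC(=O)CCCCC
F2 | step 10 | 8-fluoro-6-methoxy-3-pentyl-1H-isochromen-1-one | CCCCCc1cc2cc(OC)cc(F)c2c(=O)o1
F3 | step 10 | benzyl 4,6-bis(benzyloxy)-3-[(6-methoxy-1-oxo-3-pentyl-1H-isochromen-8-yl)oxy]-2-(2-methylideneheptyl)benzoate | C=C(CCCCC)Cc1c(Oc2cc(OC)cc3cc(CCCCC)oc(=O)c23)c(OCc2ccccc2)cc(OCc2ccccc2)c1C(=O)OCc1ccccc1
F4 | step 10 | benzyl 4,6-bis(benzyloxy)-2-[2-hydroxy-2-(hydroxymethyl)heptyl]-3-[(6-methoxy-1-oxo-3-pentyl-1H-isochromen-8-yl)oxy]benzoate (racemic) | OCC(O)(CCCCC)Cc1c(Oc2cc(OC)cc3cc(CCCCC)oc(=O)c23)c(OCc2ccccc2)cc(OCc2ccccc2)c1C(=O)OCc1ccccc1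
F0 | step 6 | none | none
F0 | step 11 | none | none
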